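**Plan**
- Retrosynthesis: the three galloyl ester C–O bonds and all benzylic protecting groups are cut first, then the C3–C4 bond of the cyclohexane. The two aldehydes so exposed go back to a vinyl and an allyl group, the C5 carbinol to a vinyl ketone, the C4–C5 bond to a Weinreb amide plus a vinyl Grignard reagent, and the C1–C2 bond to allylation of an L-malic acid acetal enolate.
- Feature used: in the cyclohexane ring (C1 = the carbinol carbon bearing CO2H), C3 and C4 are neighbouring secondary carbinol carbons with cis oxygens, and O5 on the next ring carbon is trans to O4. This is the pattern left by a chelated ketyl coupling of a 1,6-dialdehyde that carries one α-oxygen.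
- Forward: the open chain is assembled on L-malic acid (allyl at C1, vinyl at C5), both alkenes are ozonised, the only carbocycle closes last by SmI2 pinacol coupling of C3 with C4, and esterification plus hydrogenolysis finish the synthesis.
- Stereochemistry: C1 comes from L-malic acid, relayed through the cis pivalaldehyde acetal (alkylation with retention). C5 comes from reagent control in a Corey–Bakshi–Shibata reduction. C3 and C4 arise in the key step, cis to each other by samarium chelation and trans to O5 through the α-silyloxy group.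

Key step: step 10

Remark: ring positions follow quinic acid numbering (C1 bears CO2H; O3 and O4 are cis to each other and to O1; O5 is trans to O4 and cis to the carboxyl carbon). The tertiary O1 is carried as a benzyloxymethyl ether, which can be installed without forming an alkoxide and still leaves by hydrogenolysis.

Step 1
Reactants: 1 L-malic acid
Product: 2 [(2S,4S)-2-tert-butyl-5-oxo-1,3-dioxolan-4-yl]acetic acid (tert-butyl cis to the CH2CO2H arm)
Conditions: t-BuCHO, TsOH (cat.), H2SO4 (cat.), pentane, reflux, Dean–Stark; recrystallisation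
Reagents that add atoms: pivalaldehyde, CC(C)(C)C=O
Why: Acid-catalysed acetalisation under water removal closes the five-membered dioxolanone on the α-hydroxy acid unit rather than the six-membered dioxanone, and equilibration places the tert-butyl group cis to the CH2CO2H arm, so that the new acetal stereocentre records the configuration of the malate carbon.

Step 2
Reactants: 2 [(2S,4S)-2-tert-butyl-5-oxo-1,3-dioxolan-4-yl]acetic acid; 3 allyl bromide
Product: 5 [(2S,4S)-2-tert-butyl-5-oxo-4-(prop-2-en-1-yl)-1,3-dioxolan-4-yl]acetic acid (allyl trans to tert-butyl), via dilithium enolate carboxylate 4 (not isolated)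
Conditions: LiN(SiMe3)2 (2.2 equiv), THF, −78 °C; then 3, −78 → −30 °C; aq. HCl
Reagents that add atoms: none
Why: Diastereoselective enolate alkylation (self-regeneration of a stereocentre): the second equivalent of base forms the ring enolate of the lithium carboxylate, allyl bromide approaches the face opposite the tert-butyl group, and allyl thereby replaces the former hydrogen with overall retention, which fixes the quaternary carbon that becomes C1.

Step 3
Reactants: 5 [(2S,4S)-2-tert-butyl-5-oxo-4-(prop-2-en-1-yl)-1,3-dioxolan-4-yl]acetic acid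
Product: 7 2-[(2S,4S)-2-tert-butyl-5-oxo-4-(prop-2-en-1-yl)-1,3-dioxolan-4-yl]-N-methoxy-N-methylacetamide, via acyl imidazole 6 (not isolated)
Conditions: CDI, CH2Cl2, 0 °C → rt; then MeNHOMe·HCl, rt
Reagents that add atoms: N,O-dimethylhydroxylamine hydrochloride, CNOC.Cl
Why: Amide coupling through the acyl imidazole needs no strong base or nucleophile, so the hindered dioxolanone should survive while the side-chain acid becomes a Weinreb amide that later accepts exactly one vinyl group.

Step 4
Reactants: 7 2-[(2S,4S)-2-tert-butyl-5-oxo-4-(prop-2-en-1-yl)-1,3-dioxolan-4-yl]-N-methoxy-N-methylacetamide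
Product: 8 benzyl (2S)-2-hydroxy-2-{2-[methoxy(methyl)amino]-2-oxoethyl}pent-4-enoate
Conditions: BnOH (3 equiv), BnOLi (0.2 equiv), THF, 0 °C
Reagents that add atoms: benzyl alcohol, OCc1ccccc1
Why: Alkoxide-catalysed transesterification of the activated acylal-type lactone gives the benzyl ester, the hemiacetal alkoxide so released collapses to pivalaldehyde and the tertiary alcohol, the Weinreb amide is inert to benzyloxide, and the quaternary stereocentre cannot epimerise.

Step 5
Reactants: 8 benzyl (2S)-2-hydroxy-2-{2-[methoxy(methyl)amino]-2-oxoethyl}pent-4-enoate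
Product: 9 benzyl (2S)-2-[(benzyloxy)methoxy]-2-{2-[methoxy(methyl)amino]-2-oxoethyl}pent-4-enoate
Conditions: BnOCH2Cl, i-Pr2NEt, Bu4NI (cat.), CH2Cl2, 40 °C
Reagents that add atoms: benzyl chloromethyl ether, ClCOCc1ccccc1
Why: Alkoxymethylation of a hindered tertiary alcohol with the very electrophilic chloromethyl ether (iodide catalysis) under amine base is chosen over a Williamson benzylation because no alkoxide is formed that could undergo retro-aldol cleavage, and it gives an ether that the final hydrogenolysis removes.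

Step 6
Reactants: 9 benzyl (2S)-2-[(benzyloxy)methoxy]-2-{2-[methoxy(methyl)amino]-2-oxoethyl}pent-4-enoate; 10 vinylmagnesium bromide
Product: 12 benzyl (2S)-2-[(benzyloxy)methoxy]-4-oxo-2-(prop-2-en-1-yl)hex-5-enoate, via magnesium hemiaminal chelate 11 (not isolated)
Conditions: CH2=CHMgBr, THF, −78 → −20 °C; inverse quench into cold 1 M HCl
Reagents that add atoms: none
Why: Weinreb ketone synthesis: the five-membered magnesium chelate of the tetrahedral adduct resists a second addition, the benzyl ester on the fully substituted carbon is far slower towards the Grignard reagent at low temperature, and the acidic inverse quench protonates the liberated N,O-dimethylhydroxylamine before it can add to the vinyl ketone.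

Step 7
Reactants: 12 benzyl (2S)-2-[(benzyloxy)methoxy]-4-oxo-2-(prop-2-en-1-yl)hex-5-enoate
Product: 13 benzyl (2S,4R)-2-[(benzyloxy)methoxy]-4-hydroxy-2-(prop-2-en-1-yl)hex-5-enoate
Conditions: (S)-2-methyl-CBS-oxazaborolidine (20 mol %), catecholborane, toluene, −78 °C; MeOH; cold aq. NaHCO3 wash; crude used at once
Reagents that add atoms: none
Why: Corey–Bakshi–Shibata reduction: the ketone should bind to the ring boron through the lone pair on the side of the smaller methylene substituent, the vinyl group acting as the large group as with other enones, and catecholborane held on the ring nitrogen then delivers hydride to give the (4R)-carbinol that becomes C5, this borane being unreactive at −78 °C towards the two terminal alkenes and the ester.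

Step 8
Reactants: 13 benzyl (2S,4R)-2-[(benzyloxy)methoxy]-4-hydroxy-2-(prop-2-en-1-yl)hex-5-enoate
Product: 14 benzyl (2S,4R)-2-[(benzyloxy)methoxy]-4-[(tert-butyldimethylsilyl)oxy]-2-(prop-2-en-1-yl)hex-5-enoate
Conditions: TBSOTf, 2,6-lutidine, CH2Cl2, −78 °C
Reagents that add atoms: tert-butyldimethylsilyl triflate, CC(C)(C)[Si](C)(C)OS(=O)(=O)C(F)(F)F
Why: Silylation of a secondary alcohol with a silyl triflate and a hindered pyridine base is fast at −78 °C, which caps the γ-hydroxy ester before it can lactonise and installs the bulky, non-chelating O5 group that the key step relies on.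

Step 9
Reactants: 14 benzyl (2S,4R)-2-[(benzyloxy)methoxy]-4-[(tert-butyldimethylsilyl)oxy]-2-(prop-2-en-1-yl)hex-5-enoate
Product: 16 benzyl (2R,4R)-2-[(benzyloxy)methoxy]-4-[(tert-butyldimethylsilyl)oxy]-5-oxo-2-(2-oxoethyl)pentanoate, via bis-ozonide 15 (not isolated)
Conditions: O3, CH2Cl2, −78 °C (to first faint blue); N2 purge; PPh3, −78 °C → rt; short silica plug; used at once
Reagents that add atoms: ozone, [O-][O+]=O
Why: Ozonolysis with reductive work-up: both monosubstituted alkenes add ozone much faster than the benzylic C–H bonds are attacked, and triphenylphosphine reduces the two 1,2,4-trioxolanes to the C3 and C4 aldehydes without base, so that the α-silyloxy stereocentre should not epimerise.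

Step 10
Reactants: 16 benzyl (2R,4R)-2-[(benzyloxy)methoxy]-4-[(tert-butyldimethylsilyl)oxy]-5-oxo-2-(2-oxoethyl)pentanoate
Product: 17 benzyl 1-O-(benzyloxymethyl)-5-O-(tert-butyldimethylsilyl)-(−)-quinate
Conditions: SmI2 (3 equiv, 0.1 M in THF), t-BuOH (3 equiv), THF, −78 → −20 °C; aq. NaHCO3
Reagents that add atoms: none
Why: Divalent samarium transfers one electron to an aldehyde carbonyl, the resulting ketyl bound to trivalent samarium attacks the second carbonyl (or combines with its ketyl) to forge the C3–C4 bond, and tert-butanol protonates the samarium diolate. The closest known reaction type is the SmI2 pinacol cyclisation of α-alkoxy 1,6-dialdehydes from hexitols to cis-cyclohexane-1,2-diols. The cyclohexane ring closes in the 6-exo-trig mode through a chair that keeps the C5 silyloxy group and the ester equatorial and the C1 ether oxygen axial. C4 is controlled by the C5 stereocentre: the ketyl C–O bond lies anti to the bulky, non-chelating silyloxy group, so O4 should end up trans to O5. C3 is controlled by the metal: both oxygens are held on one trivalent samarium, which makes O3 cis to O4, and the axial C1 ether oxygen can bind the same metal on that face, the face on which O3 is cis to O1. The step needs aldehyde-over-ester chemoselectivity, secured by the fast reduction of two unhindered aldehydes at −78 °C without HMPA, and the cis-diol anti to O5, secured by the chelate and the α-silyloxy group; a silyl shift from O5 to O4 would not matter since step 11 removes the group.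

Step 11
Reactants: 17 benzyl 1-O-(benzyloxymethyl)-5-O-(tert-butyldimethylsilyl)-(−)-quinate
Product: 18 benzyl 1-O-(benzyloxymethyl)-(−)-quinate
Conditions: HF·pyridine, pyridine, THF, 0 °C → rt
Reagents that add atoms: none
Why: Fluoride-mediated cleavage of the secondary silyl ether under buffered, weakly acidic conditions should leave the acetal-type benzyloxymethyl ether and the benzyl ester intact and avoids the alkoxide that could close the 1,5-lactone.

Step 12
Reactants: 18 benzyl 1-O-(benzyloxymethyl)-(−)-quinate; 19 3,4,5-tris(benzyloxy)benzoyl chloride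
Product: 20 benzyl 1-O-(benzyloxymethyl)-3,4,5-tris-O-[3,4,5-tris(benzyloxy)benzoyl]-(−)-quinate
Conditions: 19 (4.5 equiv in all, three of which enter the product), DMAP, pyridine, CH2Cl2, rt → 40 °C
Reagents that add atoms: 3,4,5-tris(benzyloxy)benzoyl chloride (second equivalent of 19), O=C(Cl)c1cc(OCc2ccccc2)c(OCc2ccccc2)c(OCc2ccccc2)c1; 3,4,5-tris(benzyloxy)benzoyl chloride (third equivalent of 19), O=C(Cl)c1cc(OCc2ccccc2)c(OCc2ccccc2)c(OCc2ccccc2)c1
Why: DMAP-catalysed esterification with an acid chloride acylates all three secondary hydroxyls, each taking up one molecule of 19 while the tertiary oxygen is blocked, and an excess of the acid chloride should drive the hindered central O4 to completion, after which no free hydroxyl is left for acyl migration.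

Step 13
Reactants: 20 benzyl 1-O-(benzyloxymethyl)-3,4,5-tris-O-[3,4,5-tris(benzyloxy)benzoyl]-(−)-quinate
Product: 21 3,4,5-tri-O-galloyl-(−)-quinic acid
Conditions: H2 (1 atm), Pd/C, THF/MeOH, rt
Reagents that add atoms: none
Why: Catalytic hydrogenolysis cleaves the nine aryl benzyl ethers, the benzyl ester and the benzylic C–O bond of the benzyloxymethyl ether, whose hemiacetal loses formaldehyde to free the tertiary hydroxyl, while the aryl esters and all four stereocentres are untouched.

**Compound list**
1 | L-malic acid | OC(=O)C[C@H](O)C(=O)O | starting material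
2 | [(2S,4S)-2-tert-butyl-5-oxo-1,3-dioxolan-4-yl]acetic acid | OC(=O)C[C@@H]1O[C@H](C(C)(C)C)OC1=O | intermediate
3 | allyl bromide | C=CCBr | starting material
4 | dilithium (2S)-2-tert-butyl-5-(carboxylatomethyl)-2H-1,3-dioxol-4-olate (enolate carboxylate of 2) | [Li+].[Li+].[O-]C(=O)CC1=C([O-])O[C@@H](C(C)(C)C)O1 | intermediate
5 | [(2S,4S)-2-tert-butyl-5-oxo-4-(prop-2-en-1-yl)-1,3-dioxolan-4-yl]acetic acid | OC(=O)C[C@]1(CC=C)O[C@H](C(C)(C)C)OC1=O | intermediate
6 | 1-{[(2S,4S)-2-tert-butyl-5-oxo-4-(prop-2-en-1-yl)-1,3-dioxolan-4-yl]acetyl}-1H-imidazole | O=C(C[C@]1(CC=C)O[C@H](C(C)(C)C)OC1=O)n1ccnc1 | intermediate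
7 | 2-[(2S,4S)-2-tert-butyl-5-oxo-4-(prop-2-en-1-yl)-1,3-dioxolan-4-yl]-N-methoxy-N-methylacetamide | CON(C)C(=O)C[C@]1(CC=C)O[C@H](C(C)(C)C)OC1=O | intermediate
8 | benzyl (2S)-2-hydroxy-2-{2-[methoxy(methyl)amino]-2-oxoethyl}pent-4-enoate | CON(C)C(=O)C[C@@](O)(CC=C)C(=O)OCc1ccccc1 | intermediate
9 | benzyl (2S)-2-[(benzyloxy)methoxy]-2-{2-[methoxy(methyl)amino]-2-oxoethyl}pent-4-enoate | CON(C)C(=O)C[C@@](OCOCc1ccccc1)(CC=C)C(=O)OCc1ccccc1 | intermediate
10 | vinylmagnesium bromide | C=C[Mg]Br | starting material
11 | bromomagnesium alkoxide of the N-methoxy-N-methyl hemiaminal from 9 and 10 (hemiaminal carbon unassigned) | CON(C)C(O[Mg]Br)(C=C)C[C@@](OCOCc1ccccc1)(CC=C)C(=O)OCc1ccccc1 | intermediate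
12 | benzyl (2S)-2-[(benzyloxy)methoxy]-4-oxo-2-(prop-2-en-1-yl)hex-5-enoate | C=CC(=O)C[C@@](OCOCc1ccccc1)(CC=C)C(=O)OCc1ccccc1 | intermediate
13 | benzyl (2S,4R)-2-[(benzyloxy)methoxy]-4-hydroxy-2-(prop-2-en-1-yl)hex-5-enoate | C=C[C@H](O)C[C@@](OCOCc1ccccc1)(CC=C)C(=O)OCc1ccccc1 | intermediate
14 | benzyl (2S,4R)-2-[(benzyloxy)methoxy]-4-[(tert-butyldimethylsilyl)oxy]-2-(prop-2-en-1-yl)hex-5-enoate | C=C[C@H](O[Si](C)(C)C(C)(C)C)C[C@@](OCOCc1ccccc1)(CC=C)C(=O)OCc1ccccc1 | intermediate
15 | bis(1,2,4-trioxolane) of 14 (ozonide carbons unassigned) | C1(OCOO1)[C@H](O[Si](C)(C)C(C)(C)C)C[C@@](OCOCc1ccccc1)(CC1OCOO1)C(=O)OCc1ccccc1 | intermediate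
16 | benzyl (2R,4R)-2-[(benzyloxy)methoxy]-4-[(tert-butyldimethylsilyl)oxy]-5-oxo-2-(2-oxoethyl)pentanoate | O=C[C@H](O[Si](C)(C)C(C)(C)C)C[C@@](OCOCc1ccccc1)(CC=O)C(=O)OCc1ccccc1 | intermediate
17 | benzyl 1-O-(benzyloxymethyl)-5-O-(tert-butyldimethylsilyl)-(−)-quinate (3,4-diol cis, trans to O5) | CC(C)(C)[Si](C)(C)O[C@@H]1C[C@](OCOCc2ccccc2)(C(=O)OCc2ccccc2)C[C@@H](O)[C@H]1O | intermediate
18 | benzyl 1-O-(benzyloxymethyl)-(−)-quinate | O[C@@H]1C[C@](OCOCc2ccccc2)(C(=O)OCc2ccccc2)C[C@@H](O)[C@H]1O | intermediate
19 | 3,4,5-tris(benzyloxy)benzoyl chloride | O=C(Cl)c1cc(OCc2ccccc2)c(OCc2ccccc2)c(OCc2ccccc2)c1 | starting material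
20 | benzyl 1-O-(benzyloxymethyl)-3,4,5-tris-O-[3,4,5-tris(benzyloxy)benzoyl]-(−)-quinate | O=C(O[C@@H]1C[C@](OCOCc2ccccc2)(C(=O)OCc2ccccc2)C[C@@H](OC(=O)c2cc(OCc3ccccc3)c(OCc3ccccc3)c(OCc3ccccc3)c2)[C@H]1OC(=O)c1cc(OCc2ccccc2)c(OCc2ccccc2)c(OCc2ccccc2)c1)c1cc(OCc2ccccc2)c(OCc2ccccc2)c(OCc2ccccc2)c1 | intermediate
21 | 3,4,5-tri-O-galloyl-(−)-quinic acid | O=C(O[C@@H]1C[C@](O)(C(=O)O)C[C@@H](OC(=O)c2cc(O)c(O)c(O)c2)[C@H]1OC(=O)c1cc(O)c(O)c(O)c1)c1cc(O)c(O)c(O)c1 | target

**Count and risks**
Total steps: 13. Longest linear sequence: 13 steps, from 1 to 21.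

Steps most likely to fail:

1. Step 10. The ketyl coupling may pass through a non-chelated or wrongly folded transition state, giving the cis-diol syn to O5 or a trans-diol. The aldehydes may also simply be reduced, or the silyloxy group may be expelled from the C4 ketyl. Fallback: set out from diene 14 and close the same ring at the alkene level. Ring-closing metathesis with the second-generation Grubbs catalyst RuCl2(=CHPh)(H2IMes)(PCy3) in CH2Cl2 at 40 °C should give, with loss of ethene, benzyl (1S,5R)-1-[(benzyloxy)methoxy]-5-[(tert-butyldimethylsilyl)oxy]cyclohex-3-ene-1-carboxylate F1. Osmylation (OsO4 cat., N-methylmorpholine N-oxide, acetone/H2O) is then expected to add both oxygens to the face opposite the allylic silyloxy group, which comes back to the route at 17.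

2. Step 7. Facial discrimination may be weak because the vinyl group and the neopentyl-type methylene differ little for the catalyst, and the γ-hydroxy ester may lactonise during work-up. Fallback: set out from Weinreb amide 9. Addition of Me3SiC≡CLi (THF, −78 °C) should give benzyl (2S)-2-[(benzyloxy)methoxy]-4-oxo-2-(prop-2-en-1-yl)-6-(trimethylsilyl)hex-5-ynoate F2. Noyori transfer hydrogenation with RuCl[(R,R)-TsDPEN](p-cymene) in i-PrOH, where the alkynyl/alkyl distinction is electronic and large, is expected to give benzyl (2S,4R)-2-[(benzyloxy)methoxy]-4-hydroxy-2-(prop-2-en-1-yl)-6-(trimethylsilyl)hex-5-ynoate F3. C-desilylation with Bu4NF buffered by AcOH (THF, 0 °C) should give benzyl (2S,4R)-2-[(benzyloxy)methoxy]-4-hydroxy-2-(prop-2-en-1-yl)hex-5-ynoate F4. Semi-hydrogenation over Pd/CaCO3 poisoned with Pb(OAc)2 and quinoline (Lindlar) comes back to the route at 13, which is silylated at once as in step 8.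

3. Step 9. Ozone may over-oxidise the benzylic C–H bonds of the benzyloxymethyl ether and the benzyl ester. The labile dialdehyde may also be lost by epimerisation at the α-silyloxy carbon or β-elimination of the C1 ether while the phosphine oxide is removed. Fallback: set out from 14 and use a Lemieux–Johnson cleavage (OsO4 cat., NaIO4, 2,6-lutidine, dioxane/H2O, rt). This passes through benzyl 2-[(benzyloxy)methoxy]-4-[(tert-butyldimethylsilyl)oxy]-2-(2,3-dihydroxypropyl)-5,6-dihydroxyhexanoate F5 (C2 and C4 as in 14, new carbinol centres unassigned). Periodate should cleave it as it forms, before its γ-hydroxyl can lactonise, and the sequence comes back to the route at 16 after a simple extractive work-up.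

**Further compounds**
F1 | step 10 | benzyl (1S,5R)-1-[(benzyloxy)methoxy]-5-[(tert-butyldimethylsilyl)oxy]cyclohex-3-ene-1-carboxylate | CC(C)(C)[Si](C)(C)O[C@@H]1C[C@](OCOCc2ccccc2)(C(=O)OCc2ccccc2)CC=C1
F2 | step 7 | benzyl (2S)-2-[(benzyloxy)methoxy]-4-oxo-2-(prop-2-en-1-yl)-6-(trimethylsilyl)hex-5-ynoate | C[Si](C)(C)C#CC(=O)C[C@@](OCOCc1ccccc1)(CC=C)C(=O)OCc1ccccc1
F3 | step 7 | benzyl (2S,4R)-2-[(benzyloxy)methoxy]-4-hydroxy-2-(prop-2-en-1-yl)-6-(trimethylsilyl)hex-5-ynoate | C[Si](C)(C)C#C[C@H](O)C[C@@](OCOCc1ccccc1)(CC=C)C(=O)OCc1ccccc1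
F4 | step 7 | benzyl (2S,4R)-2-[(benzyloxy)methoxy]-4-hydroxy-2-(prop-2-en-1-yl)hex-5-ynoate | C#C[C@H](O)C[C@@](OCOCc1ccccc1)(CC=C)C(=O)OCc1ccccc1
F5 | step 9 | benzyl 2-[(benzyloxy)methoxy]-4-[(tert-butyldimethylsilyl)oxy]-2-(2,3-dihydroxypropyl)-5,6-dihydroxyhexanoate (C2 and C4 as in 14) | OCC(O)[C@H](O[Si](C)(C)C(C)(C)C)C[C@@](OCOCc1ccccc1)(CC(O)CO)C(=O)OCc1ccccc1
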